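Ring A is the ring with one hydroxyl and ring B is the diol ring.

The C40 chain is cut at C11=C12 and C11'=C12' into two C15 phosphonium salts and the C10 trienedial. Ring B is carried in from ketoisophorone; ring A is made last from an acyclic chain. Its key step is an epoxide-initiated cation–olefin cyclization: C5 of a (Z)-2-alkynylbut-2-ene attacks the CH2 terminus of an (S)-terminal epoxide, forming C4–C5 and the free (3R)-hydroxyl. It exploits the alkyne on C6 of ring A: the C6 cation is tertiary and propargylic and, flanked by quaternary C1, can lose only H5, so the tetrasubstituted C5=C6 enyne forms regiospecifically with the whole C7–C11 side chain in place.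

Key step: step 11

Remark (assumption on the chemistry): carotenoid locants are used throughout (ring A: C1–C6, hydroxyl on C3; ring B: primed locants, 3',4'-diol). The Z isomer that a Wittig reaction forms at a new disubstituted polyene double bond is assumed to equilibrate to E on mild warming.

Step 1
Reactants: 1 ketoisophorone (2,6,6-trimethylcyclohex-2-ene-1,4-dione)
Product: 2 (4S)-4-hydroxy-2,6,6-trimethylcyclohex-2-en-1-one
Conditions: RuCl[(S,S)-TsDPEN](p-cymene) (0.5 mol%), HCO2H/Et3N (5:2), CH2Cl2, rt
Reagents that add atoms: none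
Why: Noyori-type asymmetric transfer hydrogenation should reduce only the unhindered C4 carbonyl (the other carbonyl is shielded by the gem-dimethyl carbon), the chiral ruthenium hydride distinguishing the vinyl from the methylene flank to set the (S)-carbinol that becomes C3' of ring B.

Step 2
Reactants: 2 (4S)-4-hydroxy-2,6,6-trimethylcyclohex-2-en-1-one
Product: 3 tert-butyl (1S)-3,5,5-trimethyl-4-oxocyclohex-2-en-1-yl carbonate
Conditions: Boc2O, DMAP (cat.), CH2Cl2, rt
Reagents that add atoms: di-tert-butyl dicarbonate CC(C)(C)OC(=O)OC(=O)OC(C)(C)C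
Why: DMAP-catalysed O-acylation should give the tert-butyl carbonate without touching the stereocentre, installing the internal oxygen nucleophile needed in step 4.

Step 3
Reactants: 3 tert-butyl (1S)-3,5,5-trimethyl-4-oxocyclohex-2-en-1-yl carbonate; 4 (2E)-3-methylpent-2-en-4-yn-1-ol
Product: 5 tert-butyl (1S)-4-hydroxy-4-[(3E)-5-hydroxy-3-methylpent-3-en-1-yn-1-yl]-3,5,5-trimethylcyclohex-2-en-1-yl carbonate (both epimers at the new carbinol carbon)
Conditions: 4 (1.3 equiv), n-BuLi (2.6 equiv), THF, −78 °C; then 3, −78 to −30 °C; then H2O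
Reagents that add atoms: none
Why: 1,2-addition of the lithium acetylide (the alkoxide–acetylide dianion of 4) to the enone carbonyl should outrun attack on the hindered tert-butyl carbonate at low temperature, and the new tertiary carbinol centre forms as an epimer mixture that is erased in step 4.

Step 4
Reactants: 5 tert-butyl (1S)-4-hydroxy-4-[(3E)-5-hydroxy-3-methylpent-3-en-1-yn-1-yl]-3,5,5-trimethylcyclohex-2-en-1-yl carbonate
Product: 6 (3aS,7aR)-6-[(3E)-5-hydroxy-3-methylpent-3-en-1-yn-1-yl]-5,5,7-trimethyl-3a,4,5,7a-tetrahydro-1,3-benzodioxol-2-one (cis-fused cyclic carbonate of the ring B diol)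
Conditions: BF3·OEt2 (0.2 equiv), 4 Å molecular sieves, CH2Cl2, −40 °C
Reagents that add atoms: none
Why: ionisation of the tertiary allylic and propargylic alcohol should give a delocalised cation that the carbonyl oxygen of the neighbouring Boc group captures at the ring allylic terminus in a 5-exo SN1' cyclisation with loss of isobutene (Boc neighbouring-group participation, as in halocarbonate cyclisations), so the C4' oxygen arrives on the face of the C3' oxygen, the diol is cis by ring fusion, and the double bond ends at C5'=C6' in conjugation with the alkyne.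

Step 5
Reactants: 6 (3aS,7aR)-6-[(3E)-5-hydroxy-3-methylpent-3-en-1-yn-1-yl]-5,5,7-trimethyl-3a,4,5,7a-tetrahydro-1,3-benzodioxol-2-one
Product: 8 {(2E)-3-methyl-5-[(3aS,7aR)-5,5,7-trimethyl-2-oxo-3a,4,5,7a-tetrahydro-1,3-benzodioxol-6-yl]pent-2-en-4-yn-1-yl}triphenylphosphonium bromide (ring B C15 salt), via allylic bromide 7 (not isolated)
Conditions: CBr4 (1.1 equiv), PPh3 (2.3 equiv), CH2Cl2, 0 °C to rt
Reagents that add atoms: triphenylphosphine c1ccc(cc1)P(c1ccccc1)c1ccccc1; tetrabromomethane BrC(Br)(Br)Br
Why: Appel bromination of the primary allylic alcohol under neutral conditions, followed by SN2 quaternisation of the excess PPh3 by the allylic bromide, should give the salt without ionising the allylic cyclic carbonate or scrambling the (E)-alkene.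

Step 6
Reactants: 9 2,2-dimethylpent-4-enoic acid
Product: 10 4,4-dimethylhept-6-en-3-one
Conditions: EtLi (2.2 equiv), Et2O, 0 °C to rt; then 1 M HCl (inverse quench)
Reagents that add atoms: ethyllithium [Li]CC
Why: carboxylate-to-ketone synthesis, in which the second equivalent of EtLi adds to the lithium carboxylate to give a dilithium gem-diolate that cannot add again and collapses to the ethyl ketone on acidic quench.

Step 7
Reactants: 10 4,4-dimethylhept-6-en-3-one
Product: 11 (2Z)-4,4-dimethylhepta-2,6-dien-3-yl trifluoromethanesulfonate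
Conditions: KN(SiMe3)2, THF, −78 °C; then PhNTf2, −78 to 0 °C
Reagents that add atoms: N-phenylbis(trifluoromethanesulfonimide) O=S(=O)(N(c1ccccc1)S(=O)(=O)C(F)(F)F)C(F)(F)F
Why: enol triflate formation, in which kinetic enolisation (possible only on the ethyl side) should give the (Z)-enolate with the methyl turned away from the tert-alkyl group and PhNTf2 then triflates it on oxygen.

Step 8
Reactants: 11 (2Z)-4,4-dimethylhepta-2,6-dien-3-yl trifluoromethanesulfonate
Product: 12 racemic (2Z)-4,4-dimethyl-5-(oxiran-2-yl)pent-2-en-3-yl trifluoromethanesulfonate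
Conditions: mCPBA, CH2Cl2, 0 °C to rt
Reagents that add atoms: 3-chloroperoxybenzoic acid OOC(=O)c1cccc(Cl)c1
Why: Prilezhaev epoxidation should occur at the terminal alkene because the enol triflate double bond is deactivated by the triflyloxy group, and the epoxide is racemic at this stage.

Step 9
Reactants: 12 racemic (2Z)-4,4-dimethyl-5-(oxiran-2-yl)pent-2-en-3-yl trifluoromethanesulfonate
Product: 13 (2Z)-4,4-dimethyl-5-[(2S)-oxiran-2-yl]pent-2-en-3-yl trifluoromethanesulfonate
Conditions: (S,S)-(salen)Co(OAc) (trivalent cobalt; salen = N,N'-bis(3,5-di-tert-butylsalicylidene)cyclohexane-1,2-diamine dianion; 0.5 mol%), H2O (0.55 equiv), THF, 0 °C to rt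
Reagents that add atoms: none
Why: Jacobsen hydrolytic kinetic resolution, in which the (S,S)-cobalt–salen catalyst should hydrate the (R)-epoxide selectively so that the unreacted (S)-epoxide is recovered, its stereocentre becoming C3 of ring A.

Step 10
Reactants: 13 (2Z)-4,4-dimethyl-5-[(2S)-oxiran-2-yl]pent-2-en-3-yl trifluoromethanesulfonate; 4 (2E)-3-methylpent-2-en-4-yn-1-ol
Product: 14 (2E,6Z)-3-methyl-6-{2-methyl-1-[(2S)-oxiran-2-yl]propan-2-yl}octa-2,6-dien-4-yn-1-ol
Conditions: 4 (1.2 equiv), Pd(PPh3)4 (5 mol%), CuI (10 mol%), Et3N, THF, 40 °C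
Reagents that add atoms: none
Why: Sonogashira coupling of the enol triflate with the terminal alkyne should proceed with retention of the (Z)-geometry and leave the epoxide and the alcohol untouched, placing the alkyne on the future C6 together with the C7–C11 chain.

Step 11
Reactants: 14 (2E,6Z)-3-methyl-6-{2-methyl-1-[(2S)-oxiran-2-yl]propan-2-yl}octa-2,6-dien-4-yn-1-ol
Product: 15 (1R)-4-[(3E)-5-hydroxy-3-methylpent-3-en-1-yn-1-yl]-3,5,5-trimethylcyclohex-3-en-1-ol (ring A C15 diol)
Conditions: MeAlCl2 (2.5 equiv), CH2Cl2, −78 to −30 °C; then H2O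
Reagents that add atoms: none
Why: MeAlCl2 activates the epoxide, C5 of the trisubstituted enyne alkene attacks the CH2 terminus (future C4) from the backside through a chair-like transition state, and the resulting tertiary propargylic C6 cation loses H5 to give the tetrasubstituted C5=C6 bond, the Al–CH3 groups taking up both the hydroxyl proton and the proton released (as methane) so that the medium stays aprotic. The closest known reaction type is the epoxide-initiated cation–olefin cyclisation, including Lewis-acid openings of terminal epoxides at the unsubstituted carbon by tethered arenes and allylsilanes. Ring A closes in the 6-endo mode with respect to both the epoxide and the alkene. No stereocentre is created: only the C4–O bond breaks, so C3 keeps the configuration fixed in step 9 and appears as the (3R)-carbinol. The step needs attack at C4 and not C3 (attack at C3 would be a 5-endo-trig closure), attack by the alkene and not the alkyne (the alkene is the better π-nucleophile and leads to the tertiary propargylic cation), and one direction of proton loss, which is secured because C6 is flanked only by quaternary C1 and the alkyne, so that H5, axial in the chair formed from the (Z)-alkene, is the only β-hydrogen.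

Step 12
Reactants: 15 (1R)-4-[(3E)-5-hydroxy-3-methylpent-3-en-1-yn-1-yl]-3,5,5-trimethylcyclohex-3-en-1-ol
Product: 16 {(2E)-5-[(4R)-4-hydroxy-2,6,6-trimethylcyclohex-1-en-1-yl]-3-methylpent-2-en-4-yn-1-yl}triphenylphosphonium bromide (ring A C15 salt)
Conditions: PPh3·HBr, MeOH/CH2Cl2, rt
Reagents that add atoms: triphenylphosphine hydrobromide Br.c1ccc(cc1)P(c1ccccc1)c1ccccc1
Why: phosphonium salt formation by SN1-type substitution through the delocalised primary allylic cation, which the homoallylic C3 alcohol cannot form, so only C11 reacts and C3 keeps its configuration.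

Step 13
Reactants: 16 {(2E)-5-[(4R)-4-hydroxy-2,6,6-trimethylcyclohex-1-en-1-yl]-3-methylpent-2-en-4-yn-1-yl}triphenylphosphonium bromide; 17 (2E,4E,6E)-2,7-dimethylocta-2,4,6-trienedial
Product: 18 (2E,4E,6E,8E,10E)-13-[(4R)-4-hydroxy-2,6,6-trimethylcyclohex-1-en-1-yl]-2,7,11-trimethyltrideca-2,4,6,8,10-pentaen-12-ynal
Conditions: 17 (3 equiv), NaOMe (1.1 equiv), MeOH/CH2Cl2, 0 °C to rt; then EtOH, 60 °C
Reagents that add atoms: none
Why: Wittig olefination of one aldehyde of the excess symmetrical dialdehyde by the conjugated allylic ylide forms C11=C12, the excess dialdehyde suppressing double olefination and any 11Z isomer being expected to equilibrate to E on warming.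

Step 14
Reactants: 18 (2E,4E,6E,8E,10E)-13-[(4R)-4-hydroxy-2,6,6-trimethylcyclohex-1-en-1-yl]-2,7,11-trimethyltrideca-2,4,6,8,10-pentaen-12-ynal; 8 {(2E)-3-methyl-5-[(3aS,7aR)-5,5,7-trimethyl-2-oxo-3a,4,5,7a-tetrahydro-1,3-benzodioxol-6-yl]pent-2-en-4-yn-1-yl}triphenylphosphonium bromide
Product: 20 all-E target triol CNP0323983.1 (ring A 3R-hydroxy; ring B 3'S,4'R-cis-diol), via C40 cyclic carbonate 19 (not isolated)
Conditions: NaOMe (1.1 equiv), MeOH/CH2Cl2, 0 °C; then further NaOMe (0.5 equiv), rt; then EtOH, 60 °C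
Reagents that add atoms: none
Why: a second Wittig olefination forms C11'=C12', and methoxide-mediated methanolysis of the cyclic carbonate then frees the cis-3',4'-diol under basic conditions, avoiding the acid that the allylic C4' alcohol and the polyene would not tolerate.

Compound list
1 | ketoisophorone (2,6,6-trimethylcyclohex-2-ene-1,4-dione) | CC1=CC(=O)CC(C)(C)C1=O | starting material
2 | (4S)-4-hydroxy-2,6,6-trimethylcyclohex-2-en-1-one | CC1=C[C@@H](O)CC(C)(C)C1=O | intermediate
3 | tert-butyl (1S)-3,5,5-trimethyl-4-oxocyclohex-2-en-1-yl carbonate | CC1=C[C@@H](OC(=O)OC(C)(C)C)CC(C)(C)C1=O | intermediate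
4 | (2E)-3-methylpent-2-en-4-yn-1-ol | C#C/C(C)=C/CO | starting material
5 | tert-butyl (1S)-4-hydroxy-4-[(3E)-5-hydroxy-3-methylpent-3-en-1-yn-1-yl]-3,5,5-trimethylcyclohex-2-en-1-yl carbonate (epimers at the tertiary carbinol) | CC1=C[C@@H](OC(=O)OC(C)(C)C)CC(C)(C)C1(O)C#C/C(C)=C/CO | intermediate
6 | (3aS,7aR)-6-[(3E)-5-hydroxy-3-methylpent-3-en-1-yn-1-yl]-5,5,7-trimethyl-3a,4,5,7a-tetrahydro-1,3-benzodioxol-2-one | OC/C=C(C)/C#CC1=C(C)[C@@H](OC(=O)O2)[C@@H]2CC1(C)C | intermediate
7 | (3aS,7aR)-6-[(3E)-5-bromo-3-methylpent-3-en-1-yn-1-yl]-5,5,7-trimethyl-3a,4,5,7a-tetrahydro-1,3-benzodioxol-2-one | BrC/C=C(C)/C#CC1=C(C)[C@@H](OC(=O)O2)[C@@H]2CC1(C)C | intermediate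
8 | {(2E)-3-methyl-5-[(3aS,7aR)-5,5,7-trimethyl-2-oxo-3a,4,5,7a-tetrahydro-1,3-benzodioxol-6-yl]pent-2-en-4-yn-1-yl}triphenylphosphonium bromide | [Br-].C(/C=C(C)/C#CC1=C(C)[C@@H](OC(=O)O2)[C@@H]2CC1(C)C)[P+](c3ccccc3)(c4ccccc4)c5ccccc5 | intermediate
9 | 2,2-dimethylpent-4-enoic acid | C=CCC(C)(C)C(=O)O | starting material
10 | 4,4-dimethylhept-6-en-3-one | CCC(=O)C(C)(C)CC=C | intermediate
11 | (2Z)-4,4-dimethylhepta-2,6-dien-3-yl trifluoromethanesulfonate | C/C=C(\OS(=O)(=O)C(F)(F)F)C(C)(C)CC=C | intermediate
12 | racemic (2Z)-4,4-dimethyl-5-(oxiran-2-yl)pent-2-en-3-yl trifluoromethanesulfonate | C/C=C(\OS(=O)(=O)C(F)(F)F)C(C)(C)CC1CO1 | intermediate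
13 | (2Z)-4,4-dimethyl-5-[(2S)-oxiran-2-yl]pent-2-en-3-yl trifluoromethanesulfonate | C/C=C(\OS(=O)(=O)C(F)(F)F)C(C)(C)C[C@H]1CO1 | intermediate
14 | (2E,6Z)-3-methyl-6-{2-methyl-1-[(2S)-oxiran-2-yl]propan-2-yl}octa-2,6-dien-4-yn-1-ol | OC/C=C(C)/C#C/C(=C\C)C(C)(C)C[C@H]1CO1 | intermediate
15 | (1R)-4-[(3E)-5-hydroxy-3-methylpent-3-en-1-yn-1-yl]-3,5,5-trimethylcyclohex-3-en-1-ol | CC1=C(C#C/C(C)=C/CO)C(C)(C)C[C@H](O)C1 | intermediate
16 | {(2E)-5-[(4R)-4-hydroxy-2,6,6-trimethylcyclohex-1-en-1-yl]-3-methylpent-2-en-4-yn-1-yl}triphenylphosphonium bromide | [Br-].CC1=C(C#C/C(C)=C/C[P+](c2ccccc2)(c3ccccc3)c4ccccc4)C(C)(C)C[C@H](O)C1 | intermediate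
17 | (2E,4E,6E)-2,7-dimethylocta-2,4,6-trienedial | O=C/C(C)=C/C=C/C=C(C)/C=O | starting material
18 | (2E,4E,6E,8E,10E)-13-[(4R)-4-hydroxy-2,6,6-trimethylcyclohex-1-en-1-yl]-2,7,11-trimethyltrideca-2,4,6,8,10-pentaen-12-ynal | CC1=C(C#C/C(C)=C/C=C/C(C)=C/C=C/C=C(C)/C=O)C(C)(C)C[C@H](O)C1 | intermediate
19 | 3',4'-cyclic carbonate of the target (all-E) | CC1=C(C#C/C(C)=C/C=C/C(C)=C/C=C/C=C(C)/C=C/C=C(\C)C#CC2=C(C)[C@@H](OC(=O)O3)[C@@H]3CC2(C)C)C(C)(C)C[C@H](O)C1 | intermediate
20 | CNP0323983.1, all-E 7,8,7',8'-tetradehydro-β,β-carotene triol (ring A 3R-hydroxy; ring B 3'S,4'R-cis-diol) | CC1=C(C#C/C(C)=C/C=C/C(C)=C/C=C/C=C(C)/C=C/C=C(\C)C#CC2=C(C)[C@@H](O)[C@@H](O)CC2(C)C)C(C)(C)C[C@H](O)C1 | target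

Total step count: 14. Longest linear sequence: 9 steps (steps 6 to 14, from 2,2-dimethylpent-4-enoic acid).

Steps most likely to fail

Step 11 (key step). The activated epoxide may be opened by chloride from the aluminium reagent, or rearrange by hydride shift to a carbonyl compound, before the moderately nucleophilic enyne alkene reaches its primary carbon. Reversible capture of the C6 cation by the C3 alkoxide is a further diversion. The fallback closes ring A by an intramolecular enolate alkylation; it sets out from 10 and comes back at 15. Buffered mCPBA epoxidation of 10 would give racemic 4,4-dimethyl-5-(oxiran-2-yl)pentan-3-one F1. Hydrolytic kinetic resolution with the (S,S)-cobalt–salen catalyst would leave 4,4-dimethyl-5-[(2S)-oxiran-2-yl]pentan-3-one F2. LiI/AcOH would open it at the terminus to (6S)-6-hydroxy-7-iodo-4,4-dimethylheptan-3-one F3, and TBSOTf/2,6-lutidine would give its silyl ether F4. KOtBu in THF would form the only possible enolate, which displaces iodide in a 6-exo-tet alkylation to (4R)-4-[(tert-butyldimethylsilyl)oxy]-2,2,6-trimethylcyclohexan-1-one F5; the methyl-bearing carbon is an epimer mixture and later becomes sp2. KN(SiMe3)2/PhNTf2 would give the tetrasubstituted enol triflate F6. Sonogashira coupling with 4 would give the silyl-protected C15 enynol F7, and Bu4NF would remove the silyl group to return to 15.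

Step 4. The delocalised cation may lose a proton to a dienyne, or be trapped by water at the alkyne terminus (Meyer–Schuster-type rearrangement), faster than the Boc carbonyl closes. Loss of the tert-butyl group before ionisation would remove the internal nucleophile.

Step 14. E selectivity at the new C11'=C12' bond may be incomplete, and the warming used to equilibrate it may scramble the 9- and 9'-double bonds next to the alkynes. Early methanolysis of the carbonate may also make the ylide poorly soluble. The fallback uses a Horner–Wadsworth–Emmons olefination; it sets out from 6 and comes back at 20. Appel bromination with one equivalent of PPh3 at −20 °C would give bromide 7, now isolated. Arbuzov reaction with P(OEt)3 would give the allylic phosphonate F8. Deprotonation with NaN(SiMe3)2 in THF at −78 °C and addition of 18 (pre-treated with one equivalent of the same base for its hydroxyl) should give 19 with the E selectivity typical of allylic phosphonates. Catalytic K2CO3 in MeOH would then free the diol and give 20 without thermal equilibration.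

Further compounds
F1 | step 11 | racemic 4,4-dimethyl-5-(oxiran-2-yl)pentan-3-one | CCC(=O)C(C)(C)CC1CO1
F2 | step 11 | 4,4-dimethyl-5-[(2S)-oxiran-2-yl]pentan-3-one | CCC(=O)C(C)(C)C[C@H]1CO1
F3 | step 11 | (6S)-6-hydroxy-7-iodo-4,4-dimethylheptan-3-one | CCC(=O)C(C)(C)C[C@H](O)CI
F4 | step 11 | (6S)-6-[(tert-butyldimethylsilyl)oxy]-7-iodo-4,4-dimethylheptan-3-one | CCC(=O)C(C)(C)C[C@H](O[Si](C)(C)C(C)(C)C)CI
F5 | step 11 | (4R)-4-[(tert-butyldimethylsilyl)oxy]-2,2,6-trimethylcyclohexan-1-one (C6 epimers) | CC1C[C@@H](O[Si](C)(C)C(C)(C)C)CC(C)(C)C1=O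
F6 | step 11 | (4R)-4-[(tert-butyldimethylsilyl)oxy]-2,6,6-trimethylcyclohex-1-en-1-yl trifluoromethanesulfonate | CC1=C(OS(=O)(=O)C(F)(F)F)C(C)(C)C[C@H](O[Si](C)(C)C(C)(C)C)C1
F7 | step 11 | (2E)-5-{(4R)-4-[(tert-butyldimethylsilyl)oxy]-2,6,6-trimethylcyclohex-1-en-1-yl}-3-methylpent-2-en-4-yn-1-ol | CC1=C(C#C/C(C)=C/CO)C(C)(C)C[C@H](O[Si](C)(C)C(C)(C)C)C1
F8 | step 14 | diethyl {(2E)-3-methyl-5-[(3aS,7aR)-5,5,7-trimethyl-2-oxo-3a,4,5,7a-tetrahydro-1,3-benzodioxol-6-yl]pent-2-en-4-yn-1-yl}phosphonate | CCOP(=O)(OCC)C/C=C(C)/C#CC1=C(C)[C@@H](OC(=O)O2)[C@@H]2CC1(C)C
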